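**Assumption:** Angustone B has no stereocentre (it is achiral), so no enantiocontrol is needed; the only stereo-element, the cis chromene alkene, is ring-enforced.

**Retrosynthetic overview**
1. Angustone B (13) ⇒ tri-MOM ether 12 by acetal hydrolysis.
2. 12 ⇒ C2v-symmetric phenol 5 + enamino ester 11, cutting C4–C4a and O1–C2 (pyranone ring formed last). Both ortho positions of 5 are identical, so only the 6-prenyl isomer can form.
3. 5 ⇒ resorcinol: MOM protection, lithiation/prenylation between the two oxygens, then C–H borylation/oxidation at the one unhindered C–H.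
4. 11 ⇒ arylacetate 10 ⇒ cyclohexane-1,3-dione + prenal: the pyran ring is made first by [3+3] annulation, then the B-ring benzene is created by aldol/isoaromatisation without an oxidant.
5. Ring order: B-ring pyran → B-ring benzene → C-ring pyranone; the A ring comes from resorcinol.

**Route**

Step 1
Reactants: 1 resorcinol
Product: 2 1,3-bis(methoxymethoxy)benzene
Conditions: NaH, MOMCl, DMF, 0 °C → rt
Reagents that add atoms: chloromethyl methyl ether, COCCl
Why: Williamson O-alkylation of both phenols installs two ortho-directing MOM groups that are later removed together.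

Step 2
Reactants: 2; 3 prenyl bromide
Product: 4 1,3-bis(methoxymethoxy)-2-(3-methylbut-2-en-1-yl)benzene
Conditions: n-BuLi, THF, 0 °C → rt; CuI (cat.), then 3, −78 °C → rt
Reagents that add atoms: none (new atoms come from 3)
Why: Directed ortho-metalation occurs at the C–H flanked by both OMOM groups, and Cu-mediated allylation gives the linear prenyl group (SN2, not SN2′), leaving the arene C2v-symmetric.

Step 3
Reactants: 4
Product: 5 3,5-bis(methoxymethoxy)-4-(3-methylbut-2-en-1-yl)phenol
Conditions: [Ir(OMe)(cod)]2 (1.5 mol%), dtbpy, B2pin2, THF, 70 °C; then aq. NaOH, 30% H2O2, 0 °C (one pot)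
Reagents that add atoms: hydrogen peroxide, OO
Why: Sterically controlled Ir-catalysed C–H borylation takes the only C–H with no ortho substituent (para to prenyl), and basic peroxide oxidation of the ArBpin gives the phenol without touching the trisubstituted alkene.

Step 4
Reactants: 6 cyclohexane-1,3-dione; 7 3-methylbut-2-enal (prenal)
Product: 8 2,2-dimethyl-2,6,7,8-tetrahydro-5H-chromen-5-one
Conditions: ethylenediammonium diacetate (10 mol%), CH2Cl2, rt
Reagents that add atoms: none (new atoms come from 7)
Why: Knoevenagel condensation followed by oxa-6π electrocyclisation (formal [3+3]) desymmetrises the dione and places the dimethylpyran on the carbon between the two oxygens, as the B ring requires.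

Step 5
Reactants: 8; 9 ethyl glyoxylate
Product: 10 ethyl 2-[5-(methoxymethoxy)-2,2-dimethyl-2H-chromen-6-yl]acetate
Conditions: LDA, THF, −78 °C; 9; MsCl, Et3N, −78 → 0 °C; DBU, rt; then MOMCl, 0 °C → rt (telescoped)
Reagents that add atoms: chloromethyl methyl ether, COCCl
Why: Kinetic α′-enolate aldol of the vinylogous ester and E1cB dehydration give the 6-alkylidene dienone, which DBU tautomerises to the phenol (isoaromatisation, no oxidant), and the phenoxide is trapped as its MOM ether; the side chain is therefore ortho to the oxygen by construction.

Step 6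
Reactants: 10
Product: 11 ethyl 3-(dimethylamino)-2-[5-(methoxymethoxy)-2,2-dimethyl-2H-chromen-6-yl]prop-2-enoate (E/Z mixture, both converge)
Conditions: t-BuOCH(NMe2)2 (Bredereck's reagent), toluene, 100 °C
Reagents that add atoms: tert-butoxybis(dimethylamino)methane, CN(C)C(OC(C)(C)C)N(C)C
Why: Aminomethylenation of the activated arylacetate CH2 installs the future C2 at the aldehyde oxidation level and removes the acidic α-hydrogens before the organolithium step.

Step 7 (key step)
Reactants: 5; 11
Product: 12 5,7-bis(methoxymethoxy)-3-[5-(methoxymethoxy)-2,2-dimethyl-2H-chromen-6-yl]-6-(3-methylbut-2-en-1-yl)-4H-chromen-4-one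
Conditions: 5, n-BuLi (1 equiv) then s-BuLi/TMEDA (1.2 equiv), THF, −78 → −20 °C; 11, −78 → 0 °C; AcOH, rt → 40 °C
Reagents that add atoms: none
Why: Proposed new method: OLi/OMOM-cooperative ortho-lithiation of the symmetric phenoxide gives a C,O-dianion whose aryl carbon acylates the ester once (carbonyl delivered by coordination to the neighbouring OLi; the resulting vinylogous amide resists a second addition), and on acid quench the only free phenol closes the pyranone by addition–elimination of HNMe2. Because the two ortho positions of 5 are equivalent, only the 6-prenyl isoflavone can result; the closest known chemistry is aryllithium acylation by esters/Weinreb amides combined with the acid-mediated cyclisation of o-hydroxyaryl enaminones to chromones.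

Step 8
Reactants: 12
Product: 13 Angustone B
Conditions: 3 M aq. HCl, MeOH, 50 °C, monitored and stopped at full conversion
Reagents that add atoms: none
Why: Acid-catalysed acetal hydrolysis removes all three MOM groups under conditions commonly used for o-prenylphenols and 2,2-dimethylchromenes; there is no stereocentre to scramble.

**Compound list**
1 | resorcinol | Oc1cccc(O)c1 | starting material
2 | 1,3-bis(methoxymethoxy)benzene | COCOc1cccc(OCOC)c1 | intermediate
3 | prenyl bromide (1-bromo-3-methylbut-2-ene) | CC(C)=CCBr | starting material
4 | 1,3-bis(methoxymethoxy)-2-(3-methylbut-2-en-1-yl)benzene | CC(C)=CCc1c(OCOC)cccc1OCOC | intermediate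
5 | 3,5-bis(methoxymethoxy)-4-(3-methylbut-2-en-1-yl)phenol | CC(C)=CCc1c(OCOC)cc(O)cc1OCOC | intermediate
6 | cyclohexane-1,3-dione | O=C1CCCC(=O)C1 | starting material
7 | 3-methylbut-2-enal (prenal) | CC(C)=CC=O | starting material
8 | 2,2-dimethyl-2,6,7,8-tetrahydro-5H-chromen-5-one | CC1(C)C=CC2=C(O1)CCCC2=O | intermediate
9 | ethyl glyoxylate | CCOC(=O)C=O | starting material
10 | ethyl 2-[5-(methoxymethoxy)-2,2-dimethyl-2H-chromen-6-yl]acetate | CCOC(=O)Cc1ccc2OC(C)(C)C=Cc2c1OCOC | intermediate
11 | ethyl 3-(dimethylamino)-2-[5-(methoxymethoxy)-2,2-dimethyl-2H-chromen-6-yl]prop-2-enoate | CCOC(=O)C(=CN(C)C)c1ccc2OC(C)(C)C=Cc2c1OCOC | intermediate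
12 | 5,7-bis(methoxymethoxy)-3-[5-(methoxymethoxy)-2,2-dimethyl-2H-chromen-6-yl]-6-(3-methylbut-2-en-1-yl)-4H-chromen-4-one | CC(C)=CCc1c(OCOC)cc2occ(-c3ccc4OC(C)(C)C=Cc4c3OCOC)c(=O)c2c1OCOC | intermediate
13 | Angustone B, 5,7-dihydroxy-3-(5-hydroxy-2,2-dimethyl-2H-chromen-6-yl)-6-(3-methylbut-2-en-1-yl)-4H-chromen-4-one | CC(C)=CCc1c(O)cc2occ(-c3ccc4c(c3O)C=CC(C)(C)O4)c(=O)c2c1O | target

**Total steps:** 8.
**Longest linear sequence:** 5 steps (1 → 2 → 4 → 5 → 12 → 13, or 6 → 8 → 10 → 11 → 12 → 13).

**Steps most likely to fail, with fallbacks**
1. Step 7. Risks are lateral (benzylic/allylic) lithiation of the prenyl CH2, and aryl attack at the enamine carbon instead of the ester, which would lead to a 3-arylcoumarin. Fallback: split the annulation into a classical two-stage sequence. Convert 10 to its Weinreb amide, add the aryllithium from 5 (generated by ortho-bromination and Br–Li exchange) to give the deoxybenzoin, then close the ring with DMF-DMA.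
2. Step 5. The telescoped aldol/dehydration/isoaromatisation/MOM trapping may stall or give mixtures. Fallback: abandon the de novo arene construction and make 10 from a preformed arene. Condense 2,4-dihydroxybenzaldehyde with prenal to the known 5-hydroxy-2,2-dimethylchromene-6-carbaldehyde, protect as the MOM ether, and homologate the aldehyde by one carbon to the arylacetate.
3. Step 3. The iridium catalyst may borylate or isomerise the prenyl alkene. Fallback: start with the oxygen already in place instead of using C–H borylation. Phloroglucinol → 3,5-bis(methoxymethoxy)phenol → TIPS ether → lithiation/prenylation between the two OMOM groups → TBAF, giving 5.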